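## Structural features

The target is a seven-carbon polypropionate chain (C1–C7, counted from ring A) that joins two fully substituted 4-pyranones: ring A (2-ethyl-3,5-dimethyl) is bound through its C6 to C1, and ring B (3,5-dimethyl) is bound to C7 on one side and to a 3-hydroxypentan-2-yl arm (C8, C9) on the other. C1–C4 carry methyl, acetoxy, methyl, acetoxy as four contiguous stereocentres (1R,2R,3R,4R; anti, syn, anti). C5=C6 is an E-trisubstituted alkene, C7 (S) is an isolated centre that is both allylic and attached to ring B, and C8 (S) and C9 (S) form an anti methyl/hydroxyl pair. The fragile points are the acetates, which lie β to the pyranone-activated C1–H (elimination); the C2 and C9 carbinols, which are vinylogous aldol adducts of a pyranone (retro-aldol under base); the doubly activated C7–H; and the three secondary oxygens that must be told apart (C2 and C4 acetylated, C9 free). The real difficulty is the dense C1–C4 array on one side and, on the other, the remote C7 centre and the C5=C6 geometry, which no neighbouring stereocentre controls. The key step exploits hidden symmetry: the C3 methyl, C4 oxygen and C5 methyl, flanked by the C2 oxygen, are the 2,4-dimethyl-3-oxy carbons and the bridge oxygen of a meso 8-oxabicyclo[3.2.1]oct-6-ene, and the C1 methyl is a nucleophile added to one alkene carbon. The two alkene carbons become C6 of ring A and chain carbon C6. In 6 the methyl, silyloxy and methyl groups are mutually cis and lie on the face of the seven-membered ring opposite the oxygen bridge, and in 9 the ring carbons map one-to-one onto C1–C5 of 44 with the required absolute configuration, so both structures stand as drawn.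

## Logic of the disconnections

44 ⇒ 43 ⇒ 42 ⇒ 41. Cut: the O–H bond at C9 (back to a 4-methoxybenzyl ether), then the two acetyl C–O bonds at C2 and C4 (back to hydroxyls, then to silyl ethers). Reason: the acetates cannot survive any basic step, and C9–O must stay masked while C2–O and C4–O are acylated. Gain: 41 contains only robust ethers. Demand: three orthogonal oxygen masks and non-basic conditions in all three forward steps.

41 ⇒ 29 + 40. Cut: the C6–C7 bond between the alkene carbon and the carbon that carries ring B. Reason: it is the only cut that separates both pyranones, so each is made by the same three-step sequence, and it places the union after every strongly basic operation. Gain: two fragments of similar size; 40 needs no defined C7 centre. Demand: a C(sp2)–C(sp3) coupling under neutral conditions that keeps the E geometry and sets C7 by catalyst control.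

29 ⇒ 28 ⇒ 26. Cut: C6–Br back to C6–O (triflate), then the C5=C6 π bond back to a C6 aldehyde with hydrogen on C5. Reason: the C5 stereocentre delivered by the key step is absent from 44; enolisation converts it into the alkene carbon without adding or losing carbon. Gain: a simple aldehyde. Demand: E-selective enolisation (oxygen trans to C4) without β-elimination of the C4 silyl ether and without touching ring A.

26 ⇒ 24 ⇒ 23 ⇒ 21. Cut: the C6 aldehyde back to a primary silyl ether, to a 1,5-diol, and to the cyclic acetal that links O(C2) to C6. Reason: in 21 the C2 oxygen and C6 mask each other while ring A is built. Gain: no separate C2 protection during steps 9–11. Demand: cleavage of the anomeric silyl group in the presence of the C4 silyl ether, and oxidation of a primary silyl ether next to a secondary one.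

21 ⇒ 20 ⇒ 19 ⇒ 12 + 17. Cut: the ring A O–C bond (cyclodehydration), one oxidation level, then the C–C bond next to the carbon that becomes C6 of ring A (aldol). Reason: 17 already holds the other five ring A carbons with both methyls and the ethyl group. Gain: ring A reduces to an aldehyde. Demand: an aldol that neither epimerises C1 nor expels the β-oxygen at C2, and a neutral ring closure.

12 ⇒ 11 ⇒ 9. Cut: two C=O groups back to one C=C; anomeric silyl back to OH. Reason: the seven-membered ring of 9 holds C1–C6 and the ring A carbon. Its free C2 hydroxyl can reach only the C6 aldehyde in a six-membered lactol, which differentiates the two ends. Gain: an acyclic stereo-array from a ring. Demand: silylation at the lactol hydroxyl with the other aldehyde left free.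

9 ⇒ 6 + 7. Cut: the C1–CH3 bond, with re-closure of the C2–O bond to the far alkene carbon. Reason: this reveals a meso bicycle, so the four centres C2–C5 need no asymmetric synthesis of their own. Gain: five stereocentres from one catalytic step. Demand: selection of one enantiotopic alkene carbon by the ligand and exo delivery of methyl.

6 ⇒ 5 ⇒ 4 ⇒ 1 + 2. Cut: the O–Si bond, the carbinol C–H, then the two C–C bonds of the [4+3] cycloadduct. Reason: the oxyallyl cation route gives the cis-dimethyl ketone directly. Gain: two bulk chemicals. Demand: compact cycloaddition (methyls equatorial) and hydride attack from the open face (hydroxyl axial).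

40 ⇒ 38 ⇒ 37 ⇒ 36 ⇒ 34 + 17. Cut: C7–Cl, the ring B O–C bond, one oxidation level, and the aldol C–C bond, mirroring the ring A sequence. Reason: the ethyl group of 17 supplies C7 and its methyl. Gain: one diketone serves both rings. Demand: deprotonation of 38 at the ethyl CH2 and not at C8.

34 ⇒ 32 ⇒ 31 ⇒ 14. Cut: the aldehyde back to a vinyl group, the ether O–C bond, then the C8–C9 bond (crotylation). Reason: an (E)-crotyl reagent gives the anti C8/C9 pair in one step. Gain: two stereocentres from propanal. Demand: reagent control of the aldehyde face.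

17 ⇒ 16 ⇒ 13 + 14. Cut: one oxidation level, then the aldol C–C bond. Reason: both partners are bulk chemicals. Gain: none in stereochemistry; 17 has no fixed centre. Demand: none beyond clean oxidation.

## Other disconnections considered

Alternative 1: The cut is one O–C bond in each pyranone, back to the open-chain bis(1,3,5-triketone) A2. The forward key step treats A2 with PPh3 and CCl4 so that a terminal enol oxygen of each triketone closes onto the distal carbonyl, giving the C9 silyl ether A1, which is then desilylated.

- In its favour: both rings form in one operation at the very end, and C7 is simply the α-carbon of a ketone, so no C(sp2)–C(sp3) coupling is needed.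
- Against it here: A2 carries C1, C7 and C8 as α-centres of enolisable tricarbonyls, β-acetoxy ketone units at C2 and C4, and a β,γ-unsaturated ketone at C7 that can slide into conjugation. Every stereocentre must be bought by a separate aldol or alkylation.
- Comparison: on ring economy Alternative 1 is better (two rings in one step against steps 11 and 22 here). On the mode of ring closure the two plans are equal, since the same cyclodehydration is used. The chosen plan is stronger in stereocentre economy (five centres in step 4) and in the robustness of its late intermediates. Overall length should be similar.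

Alternative 2: The cut is the C3–C4 bond. The allylic propanoate A4, an (E)-enol ether with the ester on C6, is converted with LiN(i-Pr)2 and Me3SiCl into its (E)-silyl ketene acetal. This rearranges through a chair to the acid A3.

- In its favour: C3, C4 and the E C5=C6 alkene arise in one concerted, stereospecific step. The alkene geometry follows from the equatorial C7 substituent. C7 itself comes from the chiral pool and is the source of the transferred chirality.
- On the C5=C6/C7 problem this is better than the chosen plan, which relies on enolate geometry (step 15) and a catalyst-controlled coupling (step 24).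
- Against it here: A4 needs a geometrically pure enol ether and a clean ketene acetal geometry. C1, C2 and ring A must still be attached at the acid terminus with acyclic 1,2-induction.
- Comparison: the mechanism is pericyclic and metal-free, so predictability is equal or better. Structurally it delivers three stereocentres and one alkene, against five stereocentres (one later used up) in step 4. Step economy should be about equal.

Alternative 3: The cut is the C7–CH3 bond. Me2CuLi adds anti-SN2′ to the alkenyl oxirane A6, in which C3 and C6 are cis on the oxirane and the C6=C7 alkene is conjugated to ring B. The product is the allylic alcohol A5.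

- In its favour: both pyranones are already in place, each made by condensation of a pyranone anion with an aldehyde, so the plan is highly convergent. C7 and the E alkene are set together by substrate control while C4–OH is released.
- This is a known, stereospecific reaction class and is therefore better than step 24 of the chosen plan in certainty.
- Against it here: A6 requires a stereodefined trisubstituted oxirane next to C3. E selectivity rests on the s-trans conformer. The cuprate must avoid direct SN2 opening, 1,4-addition to two pyranones and deprotonation at C1.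
- Comparison: on the C7 problem Alternative 3 is stronger. On C1–C4 the chosen plan is stronger, since Alternative 3 still has to build that array by aldol steps. Step economy should be equal or slightly better for Alternative 3.

Key step: step 4

Assumption: the hands named for the ligand in step 24 and for the crotylborane in step 17 are those expected to give the drawn configurations; each antipode is equally available and would be substituted with no other change. In step 4 both hands of the ligand are available, and whichever delivers the drawn enantiomer is taken.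

Abbreviations: TBS = tert-butyldimethylsilyl, TES = triethylsilyl, PMB = 4-methoxybenzyl. Chain locants C1–C9 are those used above.

## Route

Step 1
Reactants: 1 furan; 2 2,4-dibromopentan-3-one
Product: 4 (1R,2S,4R,5S)-2,4-dimethyl-8-oxabicyclo[3.2.1]oct-6-en-3-one (meso; both methyls equatorial), via zinc oxyallyl cation 3 (not isolated)
Conditions: Zn–Cu couple, furan (excess), DME, −10 °C to rt
Reagents that add atoms: none
Why: Reductive debromination gives the W-shaped 1,3-dimethyl-2-oxyallyl cation, which adds to furan in a [4+3] cycloaddition through the compact transition state, so both methyls end up cis and equatorial; the product is meso.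

Step 2
Reactants: 4 (1R,2S,4R,5S)-2,4-dimethyl-8-oxabicyclo[3.2.1]oct-6-en-3-one
Product: 5 (1R,2R,3r,4S,5S)-2,4-dimethyl-8-oxabicyclo[3.2.1]oct-6-en-3-ol (meso; hydroxyl axial and cis to both methyls)
Conditions: LiBH(s-Bu)3, THF, −78 °C; then aq NaOH, H2O2
Reagents that add atoms: none
Why: The bulky hydride attacks the ketone from the equatorial direction, away from the etheno bridge, and places the hydroxyl axial on the same face as the two methyls (substrate-controlled ketone reduction).

Step 3
Reactants: 5 (1R,2R,3r,4S,5S)-2,4-dimethyl-8-oxabicyclo[3.2.1]oct-6-en-3-ol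
Product: 6 (1R,2S,3s,4R,5S)-3-(TBS-oxy)-2,4-dimethyl-8-oxabicyclo[3.2.1]oct-6-ene (meso)
Conditions: TBSOTf, 2,6-lutidine, CH2Cl2, 0 °C
Reagents that add atoms: tert-butyldimethylsilyl triflate, CC(C)(C)[Si](C)(C)OS(=O)(=O)C(F)(F)F
Why: Silylation of a hindered axial secondary alcohol with the silyl triflate; the TBS ether is kept because it must outlast more than twenty steps and later resist β-elimination from a C6 enolate.

Step 4
Reactants: 6 (1R,2S,3s,4R,5S)-3-(TBS-oxy)-2,4-dimethyl-8-oxabicyclo[3.2.1]oct-6-ene; 7 dimethylzinc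
Product: 9 (1S,2S,5S,6S,7R)-6-(TBS-oxy)-2,5,7-trimethylcyclohept-3-en-1-ol, via methylzinc alkoxide 8 (not isolated)
Conditions: Pd(CH3CN)2Cl2 (5 mol %), Tol-BINAP (5.5 mol %, enantiomer chosen for the configuration of 9), Zn(OTf)2 (10 mol %), Me2Zn (2 equiv), ClCH2CH2Cl, 60 °C; aq NH4Cl
Reagents that add atoms: none
Why: Methyl passes from zinc to palladium to give a cationic methylpalladium complex (divalent palladium) that carries the bisphosphine; Zn(OTf)2 helps to free a coordination site. The complex binds the strained alkene of 6 on the exo face (syn to the oxygen bridge) and inserts it in a syn carbopalladation, which forms the only new skeletal bond, C1–CH3. Syn β-oxygen elimination from the exo C–Pd bond then breaks the bridge C–O bond; the palladium alkoxide exchanges with Me2Zn to give 8 and regenerate methylpalladium, and work-up gives 9. The closest known reaction type is the palladium-catalysed enantioselective alkylative ring opening of meso oxabicyclic alkenes with dialkylzinc reagents, which covers [3.2.1] furan–oxyallyl adducts. No ring closes; the oxygen bridge opens. The new centre (C1) has its methyl cis to the liberated hydroxyl because addition is exo and syn; its absolute configuration, and that of the four formerly meso centres C2–C5, is set by the ligand, which chooses one of the two enantiotopic alkene carbons. The step needs enantiotopic-carbon selection (ligand) and exo selectivity (the endo face is blocked by the three-carbon bridge and its axial silyloxy group). β-Hydride elimination cannot compete because the only non-bridgehead β-hydrogen is endo and therefore anti to palladium.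

Step 5
Reactants: 9 (1S,2S,5S,6S,7R)-6-(TBS-oxy)-2,5,7-trimethylcyclohept-3-en-1-ol
Product: 11 2-[4-(TBS-oxy)-6-hydroxy-3,5-dimethyloxan-2-yl]propanal (lactol; anomer mixture; other centres as in 9), via secondary ozonide 10 (not isolated)
Conditions: O3, CH2Cl2, −78 °C; then PPh3, −78 °C to rt
Reagents that add atoms: ozone, [O-][O+]=O
Why: Ozonolysis cleaves the ring alkene to two aldehydes; only the C6 aldehyde is five atoms from the C2 hydroxyl and closes to a six-membered lactol, which leaves the future ring A carbon as the free aldehyde.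

Step 6
Reactants: 11 2-[4-(TBS-oxy)-6-hydroxy-3,5-dimethyloxan-2-yl]propanal
Product: 12 2-[4,6-bis(TBS-oxy)-3,5-dimethyloxan-2-yl]propanal (anomer mixture)
Conditions: TBSCl, imidazole, CH2Cl2, 0 °C
Reagents that add atoms: tert-butyldimethylsilyl chloride, CC(C)(C)[Si](C)(C)Cl
Why: The hemiacetal hydroxyl is the only hydroxyl present and is silylated under mild conditions that leave the α-branched aldehyde untouched (anomeric silyl acetal formation).

Step 7
Reactants: 13 pentan-3-one; 14 propanal
Product: 16 5-hydroxy-4-methylheptan-3-one (diastereomer mixture), via lithium enolate 15 (not isolated)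
Conditions: LiN(i-Pr)2, THF, −78 °C; then 14; aq NH4Cl
Reagents that add atoms: none
Why: Directed aldol addition of a preformed ketone enolate to an aldehyde; the two new centres are removed in the next step.

Step 8
Reactants: 16 5-hydroxy-4-methylheptan-3-one
Product: 17 4-methylheptane-3,5-dione
Conditions: Dess–Martin periodinane, CH2Cl2, rt
Reagents that add atoms: none
Why: Dess–Martin oxidation of a β-hydroxy ketone to the 1,3-diketone without cleavage.

Step 9
Reactants: 12 2-[4,6-bis(TBS-oxy)-3,5-dimethyloxan-2-yl]propanal; 17 4-methylheptane-3,5-dione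
Product: 19 8-[4,6-bis(TBS-oxy)-3,5-dimethyloxan-2-yl]-7-hydroxy-4,6-dimethylnonane-3,5-dione (mixture at the three new centres), via dilithium dianion 18 (not isolated)
Conditions: 17, LiN(i-Pr)2 (2.1 equiv), THF, −78 to 0 °C; then 12, −78 °C; aq NH4Cl
Reagents that add atoms: none
Why: The 1,3-diketone dianion reacts at its terminal carbon with the aldehyde (dianion aldol); at −78 °C addition outruns enolisation of the β-alkoxy aldehyde, so C1 is kept, and the new centres are erased in steps 10 and 11.

Step 10
Reactants: 19 8-[4,6-bis(TBS-oxy)-3,5-dimethyloxan-2-yl]-7-hydroxy-4,6-dimethylnonane-3,5-dione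
Product: 20 8-[4,6-bis(TBS-oxy)-3,5-dimethyloxan-2-yl]-4,6-dimethylnonane-3,5,7-trione (enol tautomers)
Conditions: Dess–Martin periodinane, pyridine, CH2Cl2, 0 °C to rt
Reagents that add atoms: none
Why: Buffered Dess–Martin oxidation gives the 1,3,5-triketone; the neutral medium spares the anomeric silyl acetal and the C1 centre.

Step 11
Reactants: 20 8-[4,6-bis(TBS-oxy)-3,5-dimethyloxan-2-yl]-4,6-dimethylnonane-3,5,7-trione
Product: 21 2-{1-[4,6-bis(TBS-oxy)-3,5-dimethyloxan-2-yl]ethyl}-6-ethyl-3,5-dimethyl-4H-pyran-4-one (ring A formed)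
Conditions: PPh3, CCl4, THF, rt
Reagents that add atoms: none
Why: The chlorophosphonium reagent activates one terminal enol oxygen and the other terminal enol oxygen closes the ring (6-exo addition–elimination, cyclodehydration of a 1,3,5-triketone); the conditions are near neutral, so the α-centre C1 is not enolised.

Step 12
Reactants: 21 2-{1-[4,6-bis(TBS-oxy)-3,5-dimethyloxan-2-yl]ethyl}-6-ethyl-3,5-dimethyl-4H-pyran-4-one
Product: 23 2-ethyl-6-[5-(TBS-oxy)-3,7-dihydroxy-4,6-dimethylheptan-2-yl]-3,5-dimethyl-4H-pyran-4-one (C2 and C6 diol), via lactol 22 (not isolated)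
Conditions: TBAF, AcOH (1:1), THF, 0 °C; then NaBH4, MeOH, 0 °C
Reagents that add atoms: none
Why: Buffered fluoride removes the anomeric silyl group much faster than the hindered C4 silyl ether; borohydride then reduces the lactol through its open form, while the 4-pyranone is inert and the cold, buffered medium limits retro-aldol at C2.

Step 13
Reactants: 23 2-ethyl-6-[5-(TBS-oxy)-3,7-dihydroxy-4,6-dimethylheptan-2-yl]-3,5-dimethyl-4H-pyran-4-one
Product: 24 2-ethyl-6-[5-(TBS-oxy)-4,6-dimethyl-3,7-bis(TES-oxy)heptan-2-yl]-3,5-dimethyl-4H-pyran-4-one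
Conditions: TESOTf, 2,6-lutidine, CH2Cl2, −78 to 0 °C
Reagents that add atoms: triethylsilyl triflate, CC[Si](CC)(CC)OS(=O)(=O)C(F)(F)F
Why: Exhaustive silylation of both hydroxyls; the C2 oxygen must be capped before any strong base is used, because its free alkoxide would trigger retro-aldol from ring A.

Step 14
Reactants: 24 2-ethyl-6-[5-(TBS-oxy)-4,6-dimethyl-3,7-bis(TES-oxy)heptan-2-yl]-3,5-dimethyl-4H-pyran-4-one
Product: 26 3-(TBS-oxy)-6-(6-ethyl-3,5-dimethyl-4-oxo-4H-pyran-2-yl)-2,4-dimethyl-5-(TES-oxy)heptanal (C6 aldehyde), via primary alcohol 25 (not isolated)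
Conditions: (COCl)2, DMSO, CH2Cl2, −78 to −40 °C; then Et3N, −78 °C to rt
Reagents that add atoms: none
Why: Under Swern conditions a primary TES ether is cleaved and oxidised in one pot while secondary silyl ethers stay; epimerisation at C5 is harmless because that centre is removed in step 15.

Step 15
Reactants: 26 3-(TBS-oxy)-6-(6-ethyl-3,5-dimethyl-4-oxo-4H-pyran-2-yl)-2,4-dimethyl-5-(TES-oxy)heptanal
Product: 28 (E)-enol triflate of 26 (C5=C6 with OTf trans to C4), via potassium enolate 27 (not isolated)
Conditions: KN(SiMe3)2 (1.1 equiv), THF, −78 °C; then PhNTf2, −78 to −20 °C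
Reagents that add atoms: N-phenylbis(trifluoromethanesulfonimide), O=S(=O)(N(c1ccccc1)S(=O)(=O)C(F)(F)F)C(F)(F)F
Why: The aldehyde α-hydrogen is by far the most acidic site; in the enolate the oxygen sits cis to the small C5 methyl and trans to the branched C4 substituent (allylic strain), and O-triflation fixes this as the E alkene.

Step 16
Reactants: 28 (E)-enol triflate of 26
Product: 29 2-[(6E)-7-bromo-5-(TBS-oxy)-4,6-dimethyl-3-(TES-oxy)hept-6-en-2-yl]-6-ethyl-3,5-dimethyl-4H-pyran-4-one (E-alkenyl bromide)
Conditions: Ni(cod)2 (10 mol %), LiBr, DMA/THF, rt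
Reagents that add atoms: lithium bromide, [Li+].[Br-]
Why: Nickel-catalysed exchange of an enol triflate for halide: oxidative addition to zerovalent nickel, triflate/bromide exchange and C–Br reductive elimination, with the alkene geometry expected to be retained.

Step 17
Reactants: 14 propanal
Product: 31 (3S,4R)-4-methylhex-5-en-3-ol, via borinate ester 30 (not isolated)
Conditions: (E)-crotyl-B(Ipc)2 [reagent solution prepared beforehand from (+)-Ipc2BOMe], Et2O/THF, −78 °C; then aq NaOH, H2O2
Reagents that add atoms: (E)-crotyldiisopinocampheylborane, C/C=C/CB([C@H]1C[C@H]2C[C@@H]([C@@H]1C)C2(C)C)[C@H]1C[C@H]2C[C@@H]([C@@H]1C)C2(C)C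
Why: Brown crotylboration: the closed chair transition state turns the E-crotyl geometry into the anti C8/C9 relationship, and the isopinocampheyl groups select the aldehyde face (reagent control of both new centres).

Step 18
Reactants: 31 (3S,4R)-4-methylhex-5-en-3-ol
Product: 32 1-methoxy-4-({[(3S,4R)-4-methylhex-5-en-3-yl]oxy}methyl)benzene
Conditions: NaH, 4-methoxybenzyl chloride, Bu4NI (cat.), DMF, 0 °C to rt
Reagents that add atoms: 4-methoxybenzyl chloride, COc1ccc(CCl)cc1
Why: Williamson etherification; the PMB ether survives every later step and is removed oxidatively at the end without touching acetates.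

Step 19
Reactants: 32 1-methoxy-4-({[(3S,4R)-4-methylhex-5-en-3-yl]oxy}methyl)benzene
Product: 34 (2S,3S)-3-(PMB-oxy)-2-methylpentanal, via vicinal diol 33 (not isolated)
Conditions: K2OsO4·2H2O (2 mol %), NaIO4, 2,6-lutidine, dioxane/H2O, rt
Reagents that add atoms: sodium periodate, [Na+].[O-]I(=O)(=O)=O
Why: Dihydroxylation–periodate cleavage of the terminal alkene (chosen over ozone to spare the electron-rich arene), with periodate as the terminal oxygen source relayed by the osmium catalyst; the lutidine buffer limits epimerisation at C8.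

Step 20
Reactants: 34 (2S,3S)-3-(PMB-oxy)-2-methylpentanal; 17 4-methylheptane-3,5-dione
Product: 36 (8R,9S)-7-hydroxy-9-(PMB-oxy)-4,6,8-trimethylundecane-3,5-dione (mixture at C4 C6 C7), via sodium lithium dianion 35 (not isolated)
Conditions: 17, NaH (1.0 equiv), THF, 0 °C; then LiN(i-Pr)2 (1.05 equiv), −78 to 0 °C; then 34, −78 °C; aq NH4Cl
Reagents that add atoms: none
Why: Stepwise dianion formation: NaH removes the central C–H of 17 irreversibly, LiN(i-Pr)2 then deprotonates one ethyl CH2, and the mixed sodium lithium dianion adds through its terminal carbon to the aldehyde (dianion aldol, as in step 9); the ethyl terminus of 17 that does not react becomes C7 and its methyl.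

Step 21
Reactants: 36 (8R,9S)-7-hydroxy-9-(PMB-oxy)-4,6,8-trimethylundecane-3,5-dione
Product: 37 (8S,9S)-9-(PMB-oxy)-4,6,8-trimethylundecane-3,5,7-trione (enol tautomers)
Conditions: Dess–Martin periodinane, pyridine, CH2Cl2, 0 °C to rt
Reagents that add atoms: none
Why: Dess–Martin oxidation to the triketone under buffered conditions that do not enolise C8.

Step 22
Reactants: 37 (8S,9S)-9-(PMB-oxy)-4,6,8-trimethylundecane-3,5,7-trione
Product: 38 2-ethyl-6-[(2S,3S)-3-(PMB-oxy)pentan-2-yl]-3,5-dimethyl-4H-pyran-4-one (ring B formed)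
Conditions: PPh3, CCl4, THF, rt
Reagents that add atoms: none
Why: The same neutral cyclodehydration as step 11 (6-exo closure of an enol oxygen onto the activated distal enol); C8 is not enolised.

Step 23
Reactants: 38 2-ethyl-6-[(2S,3S)-3-(PMB-oxy)pentan-2-yl]-3,5-dimethyl-4H-pyran-4-one
Product: 40 2-(1-chloroethyl)-6-[(2S,3S)-3-(PMB-oxy)pentan-2-yl]-3,5-dimethyl-4H-pyran-4-one (both C7 epimers), via lithium dienolate 39 (not isolated)
Conditions: LiN(SiMe3)2 (1.05 equiv), THF, −78 °C; then added to C2Cl6 (2 equiv), THF, −78 °C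
Reagents that add atoms: hexachloroethane, ClC(Cl)(Cl)C(Cl)(Cl)Cl
Why: Kinetic deprotonation takes the less hindered CH2 of the ethyl group and not the tertiary C8–H; the extended enolate is chlorinated at its exocyclic carbon by an electrophilic chlorine donor (enolate halogenation). No stereocontrol is needed because step 24 is stereoconvergent.

Step 24
Reactants: 29 E-alkenyl bromide; 40 2-(1-chloroethyl)-6-[(2S,3S)-3-(PMB-oxy)pentan-2-yl]-3,5-dimethyl-4H-pyran-4-one
Product: 41 coupled bis-pyranone bearing C2 OTES, C4 OTBS, C9 OPMB, (5E) and (7S)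
Conditions: NiCl2(dme) (10 mol %), (3aR,8aS)-indane-fused bis(oxazoline) ligand (11 mol %), Mn powder (3 equiv), NaI (0.5 equiv), DMA, 0 °C
Reagents that add atoms: none
Why: Proposed new method: zerovalent nickel adds oxidatively to the alkenyl bromide with retention; the chloride is reduced to a C7 radical stabilised by ring B (both epimers of 40 converge on the same planar radical); the radical is captured by the chiral alkenylnickel complex, and reductive elimination from trivalent nickel forms C6–C7 with the ligand choosing the radical face (7S) and the E geometry kept; the closest known reaction type is the nickel-catalysed asymmetric reductive cross-coupling of alkenyl bromides with 1-chloroethyl arenes, and what is new is the 4-pyranone in place of the arene and the use on a chiral, β,β-disubstituted alkenyl bromide.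

Step 25
Reactants: 41 coupled bis-pyranone bearing C2 OTES, C4 OTBS, C9 OPMB
Product: 42 C2,C4-diol bearing C9 OPMB
Conditions: HF·pyridine, pyridine, THF, 0 °C to rt
Reagents that add atoms: none
Why: Acidic fluoride removes the TES and the hindered secondary TBS ether and leaves the PMB ether; an acidic medium is chosen because basic fluoride would expose the C2 alkoxide to retro-aldol.

Step 26
Reactants: 42 C2,C4-diol bearing C9 OPMB
Product: 43 C2,C4-diacetate bearing C9 OPMB
Conditions: Ac2O, pyridine, DMAP (cat.), CH2Cl2, rt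
Reagents that add atoms: acetic anhydride, CC(=O)OC(C)=O
Why: DMAP-catalysed acetylation of both secondary hydroxyls under weakly basic conditions that do not deprotonate C1–H or C7–H.

Step 27
Reactants: 43 C2,C4-diacetate bearing C9 OPMB
Product: 44 (2R,3R,4R,5R,6E,8S)-2-(6-ethyl-3,5-dimethyl-4-oxo-4H-pyran-2-yl)-8-{6-[(2S,3S)-3-hydroxypentan-2-yl]-3,5-dimethyl-4-oxo-4H-pyran-2-yl}-4,6-dimethylnon-6-ene-3,5-diyl diacetate (target)
Conditions: DDQ, CH2Cl2/pH 7 buffer, 0 °C
Reagents that add atoms: none
Why: Oxidative cleavage of the electron-rich benzyl ether through its oxocarbenium ion; the acetates, the electron-poor pyranones and the trisubstituted alkene are not oxidised under buffered conditions.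

## Compound list

1 | furan | c1ccoc1 | starting material
2 | 2,4-dibromopentan-3-one (stereoisomer mixture) | CC(Br)C(=O)C(C)Br | starting material
3 | 1,3-dimethyl-2-oxyallyl cation as its bromozinc enolate | CC=C(O[Zn]Br)[CH+]C | intermediate
4 | (1R,2S,4R,5S)-2,4-dimethyl-8-oxabicyclo[3.2.1]oct-6-en-3-one (meso) | C1=C[C@@H]2[C@H](C)C(=O)[C@H](C)[C@H]1O2 | intermediate
5 | (1R,2R,3r,4S,5S)-2,4-dimethyl-8-oxabicyclo[3.2.1]oct-6-en-3-ol (meso) | C1=C[C@@H]2[C@H](C)[C@H](O)[C@H](C)[C@H]1O2 | intermediate
6 | (1R,2S,3s,4R,5S)-3-(TBS-oxy)-2,4-dimethyl-8-oxabicyclo[3.2.1]oct-6-ene (meso) | C1=C[C@@H]2[C@H](C)[C@H](O[Si](C)(C)C(C)(C)C)[C@H](C)[C@H]1O2 | intermediate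
7 | dimethylzinc | C[Zn]C | starting material
8 | methylzinc alkoxide of 9 | C[C@H]1C=C[C@H](C)[C@H](O[Zn]C)[C@@H](C)[C@H]1O[Si](C)(C)C(C)(C)C | intermediate
9 | (1S,2S,5S,6S,7R)-6-(TBS-oxy)-2,5,7-trimethylcyclohept-3-en-1-ol | C[C@H]1C=C[C@H](C)[C@H](O)[C@@H](C)[C@H]1O[Si](C)(C)C(C)(C)C | intermediate
10 | secondary ozonide of 9 | C[C@H]1C2OOC(O2)[C@H](C)[C@H](O)[C@@H](C)[C@H]1O[Si](C)(C)C(C)(C)C | intermediate
11 | 2-[4-(TBS-oxy)-6-hydroxy-3,5-dimethyloxan-2-yl]propanal (lactol) | O=C[C@H](C)[C@H]1[C@@H](C)[C@@H](O[Si](C)(C)C(C)(C)C)[C@@H](C)C(O)O1 | intermediate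
12 | 2-[4,6-bis(TBS-oxy)-3,5-dimethyloxan-2-yl]propanal | O=C[C@H](C)[C@H]1[C@@H](C)[C@@H](O[Si](C)(C)C(C)(C)C)[C@@H](C)C(O[Si](C)(C)C(C)(C)C)O1 | intermediate
13 | pentan-3-one | CCC(=O)CC | starting material
14 | propanal | CCC=O | starting material
15 | lithium enolate of pentan-3-one | CC=C(CC)O[Li] | intermediate
16 | 5-hydroxy-4-methylheptan-3-one | CCC(O)C(C)C(=O)CC | intermediate
17 | 4-methylheptane-3,5-dione | CCC(=O)C(C)C(=O)CC | intermediate
18 | dilithium 4-methylhepta-2,4-diene-3,5-diolate (dilithium dianion of 17) | CC=C(O[Li])C(C)=C(CC)O[Li] | intermediate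
19 | 8-[4,6-bis(TBS-oxy)-3,5-dimethyloxan-2-yl]-7-hydroxy-4,6-dimethylnonane-3,5-dione | CCC(=O)C(C)C(=O)C(C)C(O)[C@H](C)[C@H]1[C@@H](C)[C@@H](O[Si](C)(C)C(C)(C)C)[C@@H](C)C(O[Si](C)(C)C(C)(C)C)O1 | intermediate
20 | 8-[4,6-bis(TBS-oxy)-3,5-dimethyloxan-2-yl]-4,6-dimethylnonane-3,5,7-trione | CCC(=O)C(C)C(=O)C(C)C(=O)[C@H](C)[C@H]1[C@@H](C)[C@@H](O[Si](C)(C)C(C)(C)C)[C@@H](C)C(O[Si](C)(C)C(C)(C)C)O1 | intermediate
21 | 2-{1-[4,6-bis(TBS-oxy)-3,5-dimethyloxan-2-yl]ethyl}-6-ethyl-3,5-dimethyl-4H-pyran-4-one | CCc1oc([C@H](C)[C@H]2[C@@H](C)[C@@H](O[Si](C)(C)C(C)(C)C)[C@@H](C)C(O[Si](C)(C)C(C)(C)C)O2)c(C)c(=O)c1C | intermediate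
22 | 2-{1-[4-(TBS-oxy)-6-hydroxy-3,5-dimethyloxan-2-yl]ethyl}-6-ethyl-3,5-dimethyl-4H-pyran-4-one (lactol) | CCc1oc([C@H](C)[C@H]2[C@@H](C)[C@@H](O[Si](C)(C)C(C)(C)C)[C@@H](C)C(O)O2)c(C)c(=O)c1C | intermediate
23 | 2-ethyl-6-[5-(TBS-oxy)-3,7-dihydroxy-4,6-dimethylheptan-2-yl]-3,5-dimethyl-4H-pyran-4-one | CCc1oc([C@H](C)[C@H](O)[C@@H](C)[C@@H](O[Si](C)(C)C(C)(C)C)[C@@H](C)CO)c(C)c(=O)c1C | intermediate
24 | 2-ethyl-6-[5-(TBS-oxy)-4,6-dimethyl-3,7-bis(TES-oxy)heptan-2-yl]-3,5-dimethyl-4H-pyran-4-one | CCc1oc([C@H](C)[C@H](O[Si](CC)(CC)CC)[C@@H](C)[C@@H](O[Si](C)(C)C(C)(C)C)[C@@H](C)CO[Si](CC)(CC)CC)c(C)c(=O)c1C | intermediate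
25 | 2-ethyl-6-[5-(TBS-oxy)-7-hydroxy-4,6-dimethyl-3-(TES-oxy)heptan-2-yl]-3,5-dimethyl-4H-pyran-4-one | CCc1oc([C@H](C)[C@H](O[Si](CC)(CC)CC)[C@@H](C)[C@@H](O[Si](C)(C)C(C)(C)C)[C@@H](C)CO)c(C)c(=O)c1C | intermediate
26 | 3-(TBS-oxy)-6-(6-ethyl-3,5-dimethyl-4-oxo-4H-pyran-2-yl)-2,4-dimethyl-5-(TES-oxy)heptanal | CCc1oc([C@H](C)[C@H](O[Si](CC)(CC)CC)[C@@H](C)[C@@H](O[Si](C)(C)C(C)(C)C)[C@@H](C)C=O)c(C)c(=O)c1C | intermediate
27 | potassium (E)-enolate of 26 | CCc1oc([C@H](C)[C@H](O[Si](CC)(CC)CC)[C@@H](C)[C@@H](O[Si](C)(C)C(C)(C)C)/C(C)=C/O[K])c(C)c(=O)c1C | intermediate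
28 | (E)-enol triflate of 26 | CCc1oc([C@H](C)[C@H](O[Si](CC)(CC)CC)[C@@H](C)[C@@H](O[Si](C)(C)C(C)(C)C)/C(C)=C/OS(=O)(=O)C(F)(F)F)c(C)c(=O)c1C | intermediate
29 | 2-[(6E)-7-bromo-5-(TBS-oxy)-4,6-dimethyl-3-(TES-oxy)hept-6-en-2-yl]-6-ethyl-3,5-dimethyl-4H-pyran-4-one | CCc1oc([C@H](C)[C@H](O[Si](CC)(CC)CC)[C@@H](C)[C@@H](O[Si](C)(C)C(C)(C)C)/C(C)=C/Br)c(C)c(=O)c1C | intermediate
30 | diisopinocampheylborinate of 31 | C=C[C@@H](C)[C@H](CC)OB([C@H]1C[C@H]2C[C@@H]([C@@H]1C)C2(C)C)[C@H]1C[C@H]2C[C@@H]([C@@H]1C)C2(C)C | intermediate
31 | (3S,4R)-4-methylhex-5-en-3-ol | C=C[C@@H](C)[C@@H](O)CC | intermediate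
32 | 1-methoxy-4-({[(3S,4R)-4-methylhex-5-en-3-yl]oxy}methyl)benzene | C=C[C@@H](C)[C@@H](OCc1ccc(OC)cc1)CC | intermediate
33 | 4-(PMB-oxy)-3-methylhexane-1,2-diol (C2 epimers; C3 and C4 as in 32) | OCC(O)[C@@H](C)[C@@H](OCc1ccc(OC)cc1)CC | intermediate
34 | (2S,3S)-3-(PMB-oxy)-2-methylpentanal | O=C[C@@H](C)[C@@H](OCc1ccc(OC)cc1)CC | intermediate
35 | sodium lithium 4-methylhepta-2,4-diene-3,5-diolate (mixed dianion of 17) | CC=C(O[Li])C(C)=C(CC)O[Na] | intermediate
36 | (8R,9S)-7-hydroxy-9-(PMB-oxy)-4,6,8-trimethylundecane-3,5-dione | CCC(=O)C(C)C(=O)C(C)C(O)[C@@H](C)[C@@H](OCc1ccc(OC)cc1)CC | intermediate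
37 | (8S,9S)-9-(PMB-oxy)-4,6,8-trimethylundecane-3,5,7-trione | CCC(=O)C(C)C(=O)C(C)C(=O)[C@@H](C)[C@@H](OCc1ccc(OC)cc1)CC | intermediate
38 | 2-ethyl-6-[(2S,3S)-3-(PMB-oxy)pentan-2-yl]-3,5-dimethyl-4H-pyran-4-one | CCc1oc([C@@H](C)[C@@H](OCc2ccc(OC)cc2)CC)c(C)c(=O)c1C | intermediate
39 | lithium 2-ethylidene-2H-pyran-4-olate derived from 38 | CC=C1OC([C@@H](C)[C@@H](OCc2ccc(OC)cc2)CC)=C(C)C(O[Li])=C1C | intermediate
40 | 2-(1-chloroethyl)-6-[(2S,3S)-3-(PMB-oxy)pentan-2-yl]-3,5-dimethyl-4H-pyran-4-one (C7 epimers) | CC(Cl)c1oc([C@@H](C)[C@@H](OCc2ccc(OC)cc2)CC)c(C)c(=O)c1C | intermediate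
41 | coupled bis-pyranone: C2 OTES, C4 OTBS, C9 OPMB, (5E), (7S) | CCc1oc([C@H](C)[C@H](O[Si](CC)(CC)CC)[C@@H](C)[C@@H](O[Si](C)(C)C(C)(C)C)/C(C)=C/[C@H](C)c2oc([C@@H](C)[C@@H](OCc3ccc(OC)cc3)CC)c(C)c(=O)c2C)c(C)c(=O)c1C | intermediate
42 | C2,C4-diol bearing C9 OPMB | CCc1oc([C@H](C)[C@H](O)[C@@H](C)[C@@H](O)/C(C)=C/[C@H](C)c2oc([C@@H](C)[C@@H](OCc3ccc(OC)cc3)CC)c(C)c(=O)c2C)c(C)c(=O)c1C | intermediate
43 | C2,C4-diacetate bearing C9 OPMB | CCc1oc([C@H](C)[C@H](OC(C)=O)[C@@H](C)[C@@H](OC(C)=O)/C(C)=C/[C@H](C)c2oc([C@@H](C)[C@@H](OCc3ccc(OC)cc3)CC)c(C)c(=O)c2C)c(C)c(=O)c1C | intermediate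
44 | (2R,3R,4R,5R,6E,8S)-2-(6-ethyl-3,5-dimethyl-4-oxo-4H-pyran-2-yl)-8-{6-[(2S,3S)-3-hydroxypentan-2-yl]-3,5-dimethyl-4-oxo-4H-pyran-2-yl}-4,6-dimethylnon-6-ene-3,5-diyl diacetate | CCc1oc([C@H](C)[C@H](OC(C)=O)[C@@H](C)[C@@H](OC(C)=O)/C(C)=C/[C@H](C)c2oc([C@@H](C)[C@@H](O)CC)c(C)c(=O)c2C)c(C)c(=O)c1C | target

## Step count and least certain steps

Total: 27 steps. Longest linear sequence: 18 steps (1–6, 9–16, 24–27). The side branches are steps 7–8 (diketone 17, used twice) and steps 17–23 (ring B fragment 40).

Step 24 (proposed new method). Most likely failure: the catalyst does not control which face of the ring B-stabilised C7 radical is captured, because the radical is flanked by a ring methyl and the alkenyl partner is β,β-disubstituted; oxidative addition may also be slow and 40 may homocouple reductively. Fallback with known chemistry, setting out from 40 and 29 and returning at 41: zinc insertion into 40 (Zn dust, LiCl, THF) gives the secondary alkylzinc chloride F1. A Negishi coupling with 29 under zerovalent palladium (Pd2(dba)3, SPhos, THF) then gives 41 together with its C7 epimer F2. The two are separated by preparative chromatography; C7 is then set by separation and not by the catalyst.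

Step 4 (key step). Most likely failure: incomplete discrimination between the two enantiotopic alkene carbons, or carbopalladation of the hindered [3.2.1] alkene so slow that Me2Zn is consumed unproductively. Fallback, setting out from 6 and returning at 9: run the ring opening with the achiral ligand dppf at higher temperature to give racemic material, that is 9 mixed with its mirror image ent-9 F3. Esterify with (S)-O-methylmandelic acid (DCC, DMAP) to the diastereomeric esters, the mandelate of 9 F4 and the mandelate of ent-9 F5. Separate them on silica and cleave F4 with K2CO3 in MeOH to return to 9.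

Step 15. Most likely failure: loss of control over enolate geometry (for example by potassium chelation to the C4 silyloxy oxygen, which would favour the Z enolate) and β-elimination of the C4 silyloxy group from the enolate. Fallback, setting out from 26 and returning at 28: soft enolisation with TBSOTf and Et3N gives the silyl enol ether F6 without a free enolate. Its geometric isomers can be separated on silica, and the E isomer is converted into 28 by fluoride-triggered triflation (CsF, PhNTf2, DME).

Step 16. Most likely failure: erosion of alkene geometry or reduction of the C–O bond during the nickel-mediated triflate/bromide exchange. Fallback, setting out from 28 and returning at 29: stannylation under zerovalent palladium (Pd(PPh3)4, Me3SnSnMe3, LiCl, THF) gives the alkenylstannane F7 with retention. Bromodestannylation with N-bromosuccinimide, also with retention, gives 29.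

Step 23. Most likely failure: proton transfer from the product to unreacted dienolate, leading to over-chlorination or elimination to a vinylpyranone, and some deprotonation at C8 followed by loss of the PMB ether. Fallback, setting out from 38 and returning at 40: trap the same dienolate with 3-phenyl-2-(phenylsulfonyl)oxaziridine to give the secondary alcohol F8, whose alkoxide is not a carbon acid. Convert F8 into 40 with SOCl2 and pyridine.

## Further compounds

F1 | step 24 | 1-{6-[(2S,3S)-3-(PMB-oxy)pentan-2-yl]-3,5-dimethyl-4-oxo-4H-pyran-2-yl}ethylzinc chloride | CC([Zn]Cl)c1oc([C@@H](C)[C@@H](OCc2ccc(OC)cc2)CC)c(C)c(=O)c1C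
F2 | step 24 | C7 epimer of 41 (7R) | CCc1oc([C@H](C)[C@H](O[Si](CC)(CC)CC)[C@@H](C)[C@@H](O[Si](C)(C)C(C)(C)C)/C(C)=C/[C@@H](C)c2oc([C@@H](C)[C@@H](OCc3ccc(OC)cc3)CC)c(C)c(=O)c2C)c(C)c(=O)c1C
F3 | step 4 | ent-9, (1R,2R,5R,6R,7S)-6-(TBS-oxy)-2,5,7-trimethylcyclohept-3-en-1-ol | C[C@@H]1C=C[C@@H](C)[C@@H](O)[C@H](C)[C@@H]1O[Si](C)(C)C(C)(C)C
F4 | step 4 | (S)-methoxy(phenyl)acetate of 9 | C[C@H]1C=C[C@H](C)[C@H](OC(=O)[C@@H](OC)c2ccccc2)[C@@H](C)[C@H]1O[Si](C)(C)C(C)(C)C
F5 | step 4 | (S)-methoxy(phenyl)acetate of ent-9 | C[C@@H]1C=C[C@@H](C)[C@@H](OC(=O)[C@@H](OC)c2ccccc2)[C@H](C)[C@@H]1O[Si](C)(C)C(C)(C)C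
F6 | step 15 | (E)-TBS enol ether of 26 | CCc1oc([C@H](C)[C@H](O[Si](CC)(CC)CC)[C@@H](C)[C@@H](O[Si](C)(C)C(C)(C)C)/C(C)=C/O[Si](C)(C)C(C)(C)C)c(C)c(=O)c1C
F7 | step 16 | (E)-alkenyl trimethylstannane corresponding to 29 | CCc1oc([C@H](C)[C@H](O[Si](CC)(CC)CC)[C@@H](C)[C@@H](O[Si](C)(C)C(C)(C)C)/C(C)=C/[Sn](C)(C)C)c(C)c(=O)c1C
F8 | step 23 | 2-(1-hydroxyethyl)-6-[(2S,3S)-3-(PMB-oxy)pentan-2-yl]-3,5-dimethyl-4H-pyran-4-one (C7 epimers) | CC(O)c1oc([C@@H](C)[C@@H](OCc2ccc(OC)cc2)CC)c(C)c(=O)c1C
A1 | alternative 1 | C9 triethylsilyl ether of 44 | CCc1oc([C@H](C)[C@H](OC(C)=O)[C@@H](C)[C@@H](OC(C)=O)/C(C)=C/[C@H](C)c2oc([C@@H](C)[C@@H](O[Si](CC)(CC)CC)CC)c(C)c(=O)c2C)c(C)c(=O)c1C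
A2 | alternative 1 | open-chain bis(1,3,5-triketone) precursor of A1 | CCC(=O)C(C)C(=O)C(C)C(=O)[C@H](C)[C@H](OC(C)=O)[C@@H](C)[C@@H](OC(C)=O)/C(C)=C/[C@H](C)C(=O)C(C)C(=O)C(C)C(=O)[C@@H](C)[C@@H](O[Si](CC)(CC)CC)CC
A3 | alternative 2 | (2S,3R,4E,6S)-7-(TBS-oxy)-3-(PMB-oxy)-2,4,6-trimethylhept-4-enoic acid | OC(=O)[C@@H](C)[C@@H](OCc1ccc(OC)cc1)/C(C)=C/[C@H](C)CO[Si](C)(C)C(C)(C)C
A4 | alternative 2 | (E)-5-(TBS-oxy)-1-(PMB-oxy)-2,4-dimethylpent-1-en-3-yl propanoate | CCC(=O)O[C@H]([C@H](C)CO[Si](C)(C)C(C)(C)C)/C(C)=C/OCc1ccc(OC)cc1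
A5 | alternative 3 | C4 allylic alcohol bearing C2 OTES and C9 OTBS | CCc1oc([C@H](C)[C@H](O[Si](CC)(CC)CC)[C@@H](C)[C@@H](O)/C(C)=C/[C@H](C)c2oc([C@@H](C)[C@@H](O[Si](C)(C)C(C)(C)C)CC)c(C)c(=O)c2C)c(C)c(=O)c1C
A6 | alternative 3 | (6E)-alkenyl C4–C5 oxirane precursor of A5 (C3 and C6 cis on the oxirane) | CCc1oc([C@H](C)[C@H](O[Si](CC)(CC)CC)[C@@H](C)[C@H]3O[C@@]3(C)/C=C/c2oc([C@@H](C)[C@@H](O[Si](C)(C)C(C)(C)C)CC)c(C)c(=O)c2C)c(C)c(=O)c1C
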